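**Strategy.** The cyclohexene is cut along C7–C1–C2–C3=C4: C7 is read as a carboxyl carbon and C4 as a former allylic carbinol carbon, which is the retron of an ester-enolate Claisen shift. Run on the silyl ketene acetal of a D-mannose-derived δ-lactone, this single step forms C1–C2, breaks C4–O, closes the carbocycle (C1–C6) with its C3=C4 alkene and sets C1 and C2. The precursor is 2,3-O-isopropylidene-4-O-TBS-D-mannono-1,5-lactone carrying an (E)-2-(PMB-oxy)vinyl arm on sugar C5. Its dioxolane becomes the cis C1/C6 diol, its silyl ether the oxygen on ring carbon C5, and the E geometry fixes C2.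

Key step: step 11

Remark on the chemistry: carbocycles carry the target locants (C1 tertiary carbinol, C7 its CH2O carbon) and are drawn with C1→C6 clockwise and C7 up, so O2 and O5 are up and O1 and O6 down ((1R,2S,5R,6S) in the target). Sugar intermediates keep carbohydrate locants (sugar C1→C7, C2→C1, C3→C6, C4→C5, C5→C4, C6→C3, C7→C2). The D-manno lactone with an E enol ether was checked centre by centre against the rearranged acid and the target and maps correctly, so no structure needed correction.

Step 1
Reactants: 1 D-mannose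
Product: 2 benzyl α-D-mannopyranoside
Conditions: BnOH (solvent), AcCl (cat., HCl in situ), 50 °C
Reagents that add atoms: benzyl alcohol, OCc1ccccc1
Why: Fischer glycosidation under thermodynamic control should favour the α-pyranoside (anomeric effect), which fixes the pyranose ring and masks C1 as an acetal that hydrogenolysis removes later.

Step 2
Reactants: 2 benzyl α-D-mannopyranoside
Product: 4 benzyl 2,3-O-isopropylidene-α-D-mannopyranoside, via benzyl 2,3:4,6-di-O-isopropylidene-α-D-mannopyranoside 3 (not isolated)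
Conditions: Me2C(OMe)2, TsOH·H2O (cat.), acetone, rt; then H2O, rt; Et3N
Reagents that add atoms: 2,2-dimethoxypropane, COC(C)(C)OC
Why: Acid-catalysed transacetalisation should give the bis-acetonide, whose more labile six-membered 4,6-acetal is then hydrolysed selectively (kinetically controlled acetal hydrolysis), leaving the cis-fused 2,3-dioxolane.

Step 3
Reactants: 4 benzyl 2,3-O-isopropylidene-α-D-mannopyranoside
Product: 5 benzyl 4,6-di-O-(tert-butyldimethylsilyl)-2,3-O-isopropylidene-α-D-mannopyranoside
Conditions: TBSOTf, 2,6-lutidine, CH2Cl2, −20 → 0 °C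
Reagents that add atoms: tert-butyldimethylsilyl trifluoromethanesulfonate, CC(C)(C)[Si](C)(C)OS(=O)(=O)C(F)(F)F
Why: Silyl triflate with a hindered pyridine base silylates the primary and the hindered secondary hydroxyl (O-silylation), so O4 is blocked before C1 reaches the lactone level and a δ→γ lactone shift is excluded.

Step 4
Reactants: 5 benzyl 4,6-di-O-TBS-2,3-O-isopropylidene-α-D-mannopyranoside
Product: 6 4,6-di-O-TBS-2,3-O-isopropylidene-D-mannopyranose (anomeric mixture)
Conditions: H2 (1 atm), 10% Pd/C, EtOAc, rt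
Reagents that add atoms: none
Why: Catalytic hydrogenolysis cleaves only the benzylic C–O bond of the anomeric acetal, silyl ethers and acetonide being inert under neutral conditions.

Step 5
Reactants: 6 4,6-di-O-TBS-2,3-O-isopropylidene-D-mannopyranose
Product: 7 4,6-di-O-TBS-2,3-O-isopropylidene-D-mannono-1,5-lactone
Conditions: TPAP (cat.), NMO, 4 Å MS, CH2Cl2, rt
Reagents that add atoms: none
Why: Ley–Griffith oxidation converts the lactol into the δ-lactone under neutral conditions, and no free hydroxyl is left that could be oxidised or translactonise.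

Step 6
Reactants: 7 4,6-di-O-TBS-2,3-O-isopropylidene-D-mannono-1,5-lactone
Product: 8 4-O-TBS-2,3-O-isopropylidene-D-mannono-1,5-lactone
Conditions: HF·pyridine, pyridine, THF, 0 °C → rt
Reagents that add atoms: none
Why: Buffered HF·pyridine should remove the unhindered primary silyl ether much faster than the secondary one flanked by two ring substituents (sterically controlled desilylation), and the lactone tolerates these weakly acidic conditions.

Step 7
Reactants: 8 4-O-TBS-2,3-O-isopropylidene-D-mannono-1,5-lactone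
Product: 9 4-O-TBS-2,3-O-isopropylidene-D-manno-hexodialdono-1,5-lactone (the 6-aldehyde of 8)
Conditions: TEMPO (cat.), PhI(OAc)2, CH2Cl2, rt; used crude
Reagents that add atoms: none
Why: Oxoammonium (TEMPO/BAIB) oxidation of the primary alcohol stops at the aldehyde without water and needs no base, which should avoid epimerisation at sugar C5 and β-elimination of the 4-silyloxy group.

Step 8
Reactants: 10 4-methoxybenzyl alcohol
Product: 11 4-methoxybenzyl methylthiomethyl ether
Conditions: NaH, THF, 0 °C; ClCH2SMe, NaI (cat.), rt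
Reagents that add atoms: chloromethyl methyl sulfide, CSCCl
Why: Williamson alkylation of the alkoxide with the activated α-chloro sulfide gives the O,S-acetal.

Step 9
Reactants: 11 4-methoxybenzyl methylthiomethyl ether
Product: 13 [(4-methoxybenzyloxy)methyl]triphenylphosphonium chloride, via 4-methoxybenzyl chloromethyl ether 12 (not isolated)
Conditions: SO2Cl2, CH2Cl2, −78 °C → rt, evaporate; PPh3, toluene, rt → 50 °C
Reagents that add atoms: sulfuryl chloride, O=S(=O)(Cl)Cl; triphenylphosphine, c1ccc(cc1)P(c1ccccc1)c1ccccc1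
Why: Chlorinolysis of the O,S-acetal releases the chloromethyl ether, which quaternises triphenylphosphine by SN2 substitution to the alkoxymethylphosphonium salt.

Step 10
Reactants: 9 4-O-TBS-2,3-O-isopropylidene-D-manno-hexodialdono-1,5-lactone; 13 [(4-methoxybenzyloxy)methyl]triphenylphosphonium chloride
Product: 15 (6E)-4-O-TBS-6-deoxy-2,3-O-isopropylidene-7-O-(4-methoxybenzyl)-D-manno-hept-6-enono-1,5-lactone, via (4-methoxybenzyloxy)methylenetriphenylphosphorane 14 (not isolated)
Conditions: 13, KHMDS, THF, −78 °C; then 9, −78 → 0 °C; Et3N-deactivated SiO2, E isomer collected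
Reagents that add atoms: none
Why: Wittig olefination with the non-stabilised alkoxymethylene ylide should be far faster at the aldehyde than at the lactone at −78 °C and gives an E/Z enol ether mixture, from which the E isomer, the only one that leads to the target configuration at C2, is separated.

Step 11
Reactants: 15 (6E)-4-O-TBS-6-deoxy-2,3-O-isopropylidene-7-O-PMB-D-manno-hept-6-enono-1,5-lactone
Product: 18 1,6-O-isopropylidene-2-O-(4-methoxybenzyl)-5-O-TBS-1,2,5,6-tetrahydroxycyclohex-3-ene-1-carboxylic acid (CO2H, O2 and O5 up; O1 and O6 down), via trimethylsilyl ketene acetal 16 (not isolated), via trimethylsilyl ester 17 (not isolated)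
Conditions: TMSCl/Et3N (premixed), THF, −100 °C; LDA; −100 °C → rt, then 60 °C; dilute aq. citric acid
Reagents that add atoms: none
Why: Kinetic deprotonation at C1 (sugar C2) in the presence of TMSCl traps the lactone enolate as the cyclic silyl ketene acetal 16, which undergoes a concerted suprafacial [3,3] shift (Ireland–Claisen) through the E-alkoxyvinyl arm, forming C1–C2 and breaking C4–O to give silyl ester 17, hydrolysed to 18 on work-up. The closest known reaction type is the ring-contracting Ireland–Claisen rearrangement of 6-alkenyl δ-lactone silyl ketene acetals, including α-oxygenated 1,4-dioxan-2-ones, to cyclohexene- or dihydropyran-carboxylic acids. The cyclohexene closes transannularly: the two-atom tether C6–C5 allows only the boat-like, bicyclo[2.2.2]octene-type array, so the closure is a pericyclic bond shift and not an ionic exo or endo cyclisation. C1 is set by the configuration of the carbinol carbon C4 (sugar C5), because the vinyl arm reaches the ketene acetal only on its own face; C2 therefore bonds cis to the C6 ring bond, the acetonide stays cis-fused and C7 falls on the face of the C5 silyloxy group. C2 is set by the E geometry of the enol ether, which in the boat places the PMB-oxy group cis to C7 (the Z isomer would give the C2 epimer). The step needs O-silylation to outrun β-elimination of the C6 oxygen; the cis-dioxolane, which holds that C–O bond near the nodal plane of the enolate, and the internal TMSCl quench at −100 °C should secure this, and the alkoxy group on the allyl terminus should accelerate the shift.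

Step 12
Reactants: 18 the carboxylic acid
Product: 19 [1,6-O-isopropylidene-2-O-PMB-5-O-TBS-1,2,5,6-tetrahydroxycyclohex-3-en-1-yl]methanol
Conditions: LiAlH4, THF, 0 → 50 °C; Fieser work-up
Reagents that add atoms: none
Why: Hydride reduction of the carboxylic acid gives the neopentyl-type primary alcohol at C7, while silyl ether, PMB ether, acetonide and the isolated alkene are inert to LiAlH4.

Step 13
Reactants: 19 the C7 alcohol
Product: 20 the C7 acetate of 19
Conditions: Ac2O, pyridine, DMAP (cat.), CH2Cl2, rt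
Reagents that add atoms: acetic anhydride, CC(=O)OC(C)=O
Why: DMAP-catalysed acylation of the only free hydroxyl installs the C7 acetate and removes the neighbouring hydroxyl that could otherwise trap the benzylic cation of the next step as a benzylidene acetal.

Step 14
Reactants: 20 the C7 acetate
Product: 21 the C2 alcohol (7-O-acetyl-1,6-O-isopropylidene-5-O-TBS)
Conditions: DDQ, CH2Cl2/pH 7 buffer (10:1), 0 °C → rt
Reagents that add atoms: none
Why: Oxidative PMB cleavage by DDQ (benzylic hydride abstraction, then hydrolysis of the hemiacetal) frees the C2 hydroxyl without touching silyl ether, acetonide or acetate; an acetyl shift from O7 to O2 would be harmless because both are acetylated next.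

Step 15
Reactants: 21 the C2 alcohol
Product: 22 the 2,7-diacetate (1,6-O-isopropylidene-5-O-TBS)
Conditions: Ac2O, pyridine, DMAP (cat.), CH2Cl2, rt
Reagents that add atoms: acetic anhydride, CC(=O)OC(C)=O
Why: Acylation of the allylic secondary alcohol gives the C2 acetate with retention, since only the O–H bond reacts.

Step 16
Reactants: 22 the 2,7-diacetate
Product: 23 2,7-di-O-acetyl triol (free hydroxyls at C1, C5 and C6)
Conditions: TFA/H2O (9:1), 0 °C → rt
Reagents that add atoms: none
Why: Aqueous acid cleaves the silyl ether and the cis-dioxolane in one operation (acid-catalysed solvolysis), under conditions where acetates survive and acyl shifts are slow.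

Step 17
Reactants: 23 the triol diacetate
Product: 24 [(1R,2S,5R,6S)-2-acetoxy-5,6-bis(benzoyloxy)-1-hydroxycyclohex-3-en-1-yl]methyl acetate (target)
Conditions: BzCl, pyridine, DMAP (cat.), CH2Cl2, 0 °C → rt
Reagents that add atoms: benzoyl chloride, O=C(Cl)c1ccccc1
Why: Esterification discriminates sterically between the two secondary hydroxyls at C5 and C6, which are benzoylated, and the tertiary C1 hydroxyl, which is not.

**Compound list**

1 | D-mannose | O=C[C@@H](O)[C@@H](O)[C@H](O)[C@H](O)CO | starting material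
2 | benzyl α-D-mannopyranoside | O(Cc1ccccc1)[C@@H]2[C@@H](O)[C@@H](O)[C@H](O)[C@@H](CO)O2 | intermediate
3 | benzyl 2,3:4,6-di-O-isopropylidene-α-D-mannopyranoside | O(Cc1ccccc1)[C@@H]2[C@H]3OC(C)(C)O[C@H]3[C@@H]4OC(C)(C)OC[C@H]4O2 | intermediate
4 | benzyl 2,3-O-isopropylidene-α-D-mannopyranoside | O(Cc1ccccc1)[C@@H]2[C@H]3OC(C)(C)O[C@H]3[C@H](O)[C@@H](CO)O2 | intermediate
5 | benzyl 4,6-di-O-TBS-2,3-O-isopropylidene-α-D-mannopyranoside | O(Cc1ccccc1)[C@@H]2[C@H]3OC(C)(C)O[C@H]3[C@H](O[Si](C)(C)C(C)(C)C)[C@@H](CO[Si](C)(C)C(C)(C)C)O2 | intermediate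
6 | 4,6-di-O-TBS-2,3-O-isopropylidene-D-mannopyranose | OC1[C@H]2OC(C)(C)O[C@H]2[C@H](O[Si](C)(C)C(C)(C)C)[C@@H](CO[Si](C)(C)C(C)(C)C)O1 | intermediate
7 | 4,6-di-O-TBS-2,3-O-isopropylidene-D-mannono-1,5-lactone | O=C1[C@H]2OC(C)(C)O[C@H]2[C@H](O[Si](C)(C)C(C)(C)C)[C@@H](CO[Si](C)(C)C(C)(C)C)O1 | intermediate
8 | 4-O-TBS-2,3-O-isopropylidene-D-mannono-1,5-lactone | O=C1[C@H]2OC(C)(C)O[C@H]2[C@H](O[Si](C)(C)C(C)(C)C)[C@@H](CO)O1 | intermediate
9 | 4-O-TBS-2,3-O-isopropylidene-D-manno-hexodialdono-1,5-lactone | O=C1[C@H]2OC(C)(C)O[C@H]2[C@H](O[Si](C)(C)C(C)(C)C)[C@@H](C=O)O1 | intermediate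
10 | 4-methoxybenzyl alcohol | COc1ccc(CO)cc1 | starting material
11 | 4-methoxybenzyl methylthiomethyl ether | COc1ccc(COCSC)cc1 | intermediate
12 | 4-methoxybenzyl chloromethyl ether | COc1ccc(COCCl)cc1 | intermediate
13 | [(4-methoxybenzyloxy)methyl]triphenylphosphonium chloride | COc1ccc(COC[P+](c2ccccc2)(c2ccccc2)c2ccccc2)cc1.[Cl-] | intermediate
14 | (4-methoxybenzyloxy)methylenetriphenylphosphorane | COc1ccc(COC=P(c2ccccc2)(c2ccccc2)c2ccccc2)cc1 | intermediate
15 | (6E)-4-O-TBS-6-deoxy-2,3-O-isopropylidene-7-O-(4-methoxybenzyl)-D-manno-hept-6-enono-1,5-lactone | O=C1[C@H]2OC(C)(C)O[C@H]2[C@H](O[Si](C)(C)C(C)(C)C)[C@@H](/C=C/OCc3ccc(OC)cc3)O1 | intermediate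
16 | trimethylsilyl ketene acetal of 15 | C[Si](C)(C)OC1=C2OC(C)(C)O[C@H]2[C@H](O[Si](C)(C)C(C)(C)C)[C@@H](/C=C/OCc3ccc(OC)cc3)O1 | intermediate
17 | trimethylsilyl ester of 18 | C[Si](C)(C)OC(=O)[C@@]1(O2)[C@@H](OCc3ccc(OC)cc3)C=C[C@@H](O[Si](C)(C)C(C)(C)C)[C@@H]1OC2(C)C | intermediate
18 | 1,6-O-isopropylidene-2-O-PMB-5-O-TBS-1,2,5,6-tetrahydroxycyclohex-3-ene-1-carboxylic acid | OC(=O)[C@@]1(O2)[C@@H](OCc3ccc(OC)cc3)C=C[C@@H](O[Si](C)(C)C(C)(C)C)[C@@H]1OC2(C)C | intermediate
19 | C7 alcohol (1,6-O-isopropylidene-2-O-PMB-5-O-TBS) | OC[C@@]1(O2)[C@@H](OCc3ccc(OC)cc3)C=C[C@@H](O[Si](C)(C)C(C)(C)C)[C@@H]1OC2(C)C | intermediate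
20 | C7 acetate (1,6-O-isopropylidene-2-O-PMB-5-O-TBS) | CC(=O)OC[C@@]1(O2)[C@@H](OCc3ccc(OC)cc3)C=C[C@@H](O[Si](C)(C)C(C)(C)C)[C@@H]1OC2(C)C | intermediate
21 | C2 alcohol (7-O-acetyl-1,6-O-isopropylidene-5-O-TBS) | CC(=O)OC[C@@]1(O2)[C@@H](O)C=C[C@@H](O[Si](C)(C)C(C)(C)C)[C@@H]1OC2(C)C | intermediate
22 | 2,7-diacetate (1,6-O-isopropylidene-5-O-TBS) | CC(=O)OC[C@@]1(O2)[C@@H](OC(C)=O)C=C[C@@H](O[Si](C)(C)C(C)(C)C)[C@@H]1OC2(C)C | intermediate
23 | 2,7-di-O-acetyl triol (1-, 5-, 6-OH free) | CC(=O)OC[C@@]1(O)[C@@H](OC(C)=O)C=C[C@@H](O)[C@@H]1O | intermediate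
24 | [(1R,2S,5R,6S)-2-acetoxy-5,6-bis(benzoyloxy)-1-hydroxycyclohex-3-en-1-yl]methyl acetate | CC(=O)OC[C@@]1(O)[C@@H](OC(C)=O)C=C[C@@H](OC(=O)c2ccccc2)[C@@H]1OC(=O)c1ccccc1 | target

**Step count.** Total steps: 17. Longest linear sequence: 15 (steps 1–7 and 10–17; steps 8–9 make the Wittig salt).

**Steps most likely to fail**

1. Step 11. The lithium enolate may lose the C6 oxygen by β-elimination faster than it is silylated, or the silyl ketene acetal may fail to reach the boat array and revert to lactone on work-up. The fallback uses no lactone enolate and no sigmatropic step; it sets out from 5 and comes back to the route at 22. Selective cleavage of the primary silyl ether (HF·pyridine) would give benzyl 4-O-TBS-2,3-O-isopropylidene-α-D-mannopyranoside F1. Appel-type iodination (I2, PPh3, imidazole) would give the 6-deoxy-6-iodo glycoside F2, and Bernet–Vasella fragmentation (Zn, THF/H2O) would give 5,6-dideoxy-2,3-O-isopropylidene-4-O-TBS-D-lyxo-hex-5-enose F3. A crossed aldol reaction with formaldehyde (aq. CH2O, K2CO3, MeOH), entering anti to the C3 substituent of the dioxolane, would give the 2-C-hydroxymethyl aldehyde F4, which carries the future C1 and C7; acetylation would give its acetate F5. Vinylmagnesium bromide with MgBr2·OEt2 at −78 °C, attacking the α-chelate from the acetoxymethyl side, is expected to give the vinyl carbinol F6 with the C2 configuration of the target; this selectivity is the weak point of the fallback and the epimers would otherwise be separated after ring closure. Acetylation to the diene diacetate F7 and ring-closing metathesis (Grubbs second-generation catalyst, CH2Cl2, 40 °C) would then give 22.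

2. Step 10. The olefination may deliver mostly the unwanted Z geometry, and the basic ylide may epimerise sugar C5, eliminate the 4-silyloxy group or add to the lactone. The fallback is non-basic and stereospecific; it sets out from 9 and comes back at 15. Takai–Utimoto boron olefination (CrCl2, Cl2CHBpin, LiI, THF) would give the (E)-alkenyl pinacol boronate F8. Chan–Evans–Lam coupling with 10 (Cu(OAc)2, Et3N, 4 Å MS, CH2Cl2, air, rt) would give 15 with retention of the E geometry.

3. Step 16. The hindered allylic silyl ether may cleave only at an acid strength that also starts solvolysis or migration of the acetates once three hydroxyls are free. The fallback acylates each hydroxyl as it is released; it sets out from 22 and comes back at 24. HF·pyridine would give the C5 alcohol F9, and benzoylation (BzCl, pyridine) the 5-benzoate F10. Mild hydrolysis of the acetonide alone (80% aq. AcOH, 60 °C) would give the 1,6-diol F11, and benzoylation of its secondary hydroxyl (BzCl, pyridine, DMAP) would give 24.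

**Further compounds**

F1 | step 11 | benzyl 4-O-TBS-2,3-O-isopropylidene-α-D-mannopyranoside | O(Cc1ccccc1)[C@@H]2[C@H]3OC(C)(C)O[C@H]3[C@H](O[Si](C)(C)C(C)(C)C)[C@@H](CO)O2
F2 | step 11 | benzyl 6-deoxy-6-iodo-4-O-TBS-2,3-O-isopropylidene-α-D-mannopyranoside | O(Cc1ccccc1)[C@@H]2[C@H]3OC(C)(C)O[C@H]3[C@H](O[Si](C)(C)C(C)(C)C)[C@@H](CI)O2
F3 | step 11 | 5,6-dideoxy-2,3-O-isopropylidene-4-O-TBS-D-lyxo-hex-5-enose | O=C[C@H]1OC(C)(C)O[C@H]1[C@H](O[Si](C)(C)C(C)(C)C)C=C
F4 | step 11 | 5,6-dideoxy-2-C-(hydroxymethyl)-2,3-O-isopropylidene-4-O-TBS-D-lyxo-hex-5-enose | O=C[C@@]1(CO)OC(C)(C)O[C@H]1[C@H](O[Si](C)(C)C(C)(C)C)C=C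
F5 | step 11 | 2-C-(acetoxymethyl)-5,6-dideoxy-2,3-O-isopropylidene-4-O-TBS-D-lyxo-hex-5-enose | O=C[C@@]1(COC(C)=O)OC(C)(C)O[C@H]1[C@H](O[Si](C)(C)C(C)(C)C)C=C
F6 | step 11 | vinyl carbinol (octa-1,7-diene; 3-OH, 4-C-acetoxymethyl, 4,5-O-isopropylidene, 6-O-TBS; configured as C2, C1, C6, C5 of the target) | CC(=O)OC[C@]1([C@@H](O)C=C)OC(C)(C)O[C@H]1[C@H](O[Si](C)(C)C(C)(C)C)C=C
F7 | step 11 | diene diacetate (3-O-acetate of F6) | CC(=O)OC[C@]1([C@@H](OC(C)=O)C=C)OC(C)(C)O[C@H]1[C@H](O[Si](C)(C)C(C)(C)C)C=C
F8 | step 10 | (6E)-4-O-TBS-6,7-dideoxy-2,3-O-isopropylidene-7-(pinacolatoboryl)-D-manno-hept-6-enono-1,5-lactone | O=C1[C@H]2OC(C)(C)O[C@H]2[C@H](O[Si](C)(C)C(C)(C)C)[C@@H](/C=C/B3OC(C)(C)C(C)(C)O3)O1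
F9 | step 16 | C5 alcohol (2,7-di-O-acetyl-1,6-O-isopropylidene) | CC(=O)OC[C@@]1(O2)[C@@H](OC(C)=O)C=C[C@@H](O)[C@@H]1OC2(C)C
F10 | step 16 | 5-benzoate (2,7-di-O-acetyl-1,6-O-isopropylidene) | CC(=O)OC[C@@]1(O2)[C@@H](OC(C)=O)C=C[C@@H](OC(=O)c3ccccc3)[C@@H]1OC2(C)C
F11 | step 16 | 1,6-diol (2,7-di-O-acetyl-5-O-benzoyl) | CC(=O)OC[C@@]1(O)[C@@H](OC(C)=O)C=C[C@@H](OC(=O)c2ccccc2)[C@@H]1O
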